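We count what a catalyst does before it dies.

the same everywhere: substrate 48 mM

| flask | reagent | free catalyst | remark | time |
|---|---|---|---|---|
| alder | 48 mM | 3.8 mM | run made earlier |  |
| larch | 48 mM | 41 mM | run made earlier |  |
| oak | 48 mM | 420 mM | run made earlier |  |
| noon | 48.0 mM | 4.0 mM |  | 4.0 min |
| dawn | 48.0 mM | 12 mM |  | 4.0 min |
| winter | 48.0 mM | 40 mM |  | 4.0 min |
| summer | 48.0 mM | 120 mM |  | 4.0 min |
| spring | 48.0 mM | 400 mM |  | 4.0 min |

| run | time / min | product / % |
|---|---|---|
| alder | 0.667 | 2.6 |
| alder | 1.33 | 3.7 |
| alder | 2.00 | 3.3 |
| alder | 3.00 | 3.1 |
| larch | 0.333 | 21.2 |
| larch | 1.00 | 33.2 |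
| larch | 2.00 | 33.2 |
| larch | 3.00 | 35.4 |
| oak | 0.333 | 4.4 |
| oak | 1.00 | 2.0 |
| oak | 2.00 | 2.8 |
| oak | 3.00 | 3.1 |

(each reading ± 1 percentage point)

- the numbers in the tables scatter with a standard deviation of 1 percentage point
- steps thought possible: substrate + free catalyst -> catalyst intermediate A; catalyst intermediate A -> catalyst intermediate B; catalyst intermediate C -> free catalyst + product; reagent + free catalyst -> spent catalyst; reagent + catalyst intermediate B <-> catalyst intermediate C
- "hardly changes" means that all values lie within two and a half points (for a concentration: within two and a half percent of the largest)

- amount of product at the end, in percent of the substrate charged for noon, dawn, winter, summer, spring, in this order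
- how the row runs (falls all the way / hardly changes / falls, then rises / rises all the way / rises, then falls)

The runs form a ladder of stopping times. Oak, with free catalyst at 8.75 of the substrate charge, is flat within the scatter from its first reading at 0.333 min. Larch, at 0.854, still gains up to 1.00 min, and alder, at 0.0792, is flat by 1.33 min. Alder and larch are flat well before 4.0 min, and oak is too, so we read the row as end states.

On the alder rung, free catalyst has two fates at any moment: substrate takes it into the cycle, which hands it back with one product, or reagent turns it into spent catalyst. Alder's plateau reads 0.425 product per catalyst charged, with the scatter of its readings. This is the entry ratio, entries into the cycle per death, a selectivity factor. Each catalyst then costs 1.43 reagent, one for its death and the rest for its products, but 0.425 substrate, so with equal charges of the two reagent falls faster than substrate and the ratio drifts upward as the flask runs.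

Our reckoning follows. For noon, the load of 0.0833 times the ratio gives 3.54%. For dawn, the load of 0.250 gives 10.6%, and the drift points a little above that. Winter's catalyst would demand 1.19 of the reagent charge, more than there is, so reagent is the limiting reagent there. Sharing the reagent by the ratio, the two charges being equal, gives 29.8% product, but larch's readings stand higher, at 33.2% to 35.4%, as the drift suggests, and we take larch's level for winter. Spring sits beside oak, whose readings average 3.07%. For summer we reckon no number and expect a value between larch's level and oak's.

For its low loadings the forecast says “Yield scales with catalyst”, and it prints 3.5%, 11%, 33%, 14%, 3.2%, so the row rises, then falls. It calls its summer value the uncertain one.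

The flasks give 3.34%, 11.0%, 34.5%, 12.1%, 3.34%, and the row rises, then falls.

    substrate + free catalyst → catalyst intermediate A (k = 1.92 M⁻¹ s⁻¹)
    catalyst intermediate A → catalyst intermediate B (k = 52.0 s⁻¹)
    catalyst intermediate C → free catalyst + product (k = 7.44 s⁻¹)
    reagent + free catalyst → spent catalyst (k = 4.97 M⁻¹ s⁻¹)
    reagent + catalyst intermediate B ⇌ catalyst intermediate C (K = 2.29 M⁻¹, k = 7.02 M⁻¹ s⁻¹)

In noon, the step from reagent and free catalyst to spent catalyst had 96% of its turnover up to the asked time behind it after 0.400 min. By 2.00 min, spent catalyst stood at >99.9% of the catalyst charged, with substrate at 96.7% and reagent at 88.3% of their charges. The entry ratio gave 3.54% for noon's product, and the flask holds 3.34%. For dawn, the same ratio, applied to reagent this time, gave 64.4% of the reagent left, and dawn holds 64%.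

The readings were generated by integration for substances that don't exist, noise included.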